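## The problem

Ciwujiatone (15) is an oxolane, labelled here O-1, C-2, C-3, C-4, C-5. It carries ring A (4-hydroxy-3,5-dimethoxyphenyl) on C-2, a CH2OH group on C-3 and the aroyl group of ring B (the same aryl group, on the ketone) on C-4; C-5 is an unsubstituted CH2. In these labels the configuration is 2S,3R,4R, that is 2,3-trans and 3,4-cis; the systematic names below number the ring the other way round, (3R,4R,5S).

The skeleton is two identical C6C3 units joined by the C-3–C-4 bond. A synthesis must make that bond between two stereocentres, close the ether O-1 between C-2 and C-5, and end with a ketone on one half and a primary alcohol on the other.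

The three stereocentres differ in kind. C-2 is a p-hydroxybenzylic ether that can ionize and re-close, so it can be left to settle trans to C-3. C-4 is α to the ketone and epimerizable, and the 3,4-cis arrangement is probably not the one an open β-alkoxy ketone prefers. C-3 has no such handle, must be set absolutely, and is the centre that can control the other two.

The molecule tolerates little. Base opens the β-alkoxy ketone (O-1–C-5 is β to the carbonyl group) or epimerizes C-4, acid ionizes C-2–O-1, and oxidants attack two electron-rich phenols.

Two features make the key step possible. First, C-2 bears a donor (ring A) and C-4 an acceptor (the ketone carbon), 1,3 to each other across C-3, and they are bridged by O-1–C-5, one oxygen and one unsubstituted carbon. This is what a 2-aryl-1-formylcyclopropane (three-membered ring C-2/C-3/C-4, formyl group = C-5 and O-1) becomes on Cloke–Wilson ring expansion. Second, the CH2OH group on C-3 and the ketone carbon on C-4, being cis, are the two ends of a γ-lactone opened by an aryl nucleophile. That lactone is also the ester tether between a sinapyl alcohol and a diazo carbon, so the three-membered ring can be closed by intramolecular, catalyst-controlled carbene transfer.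

## Retrosynthesis

**15 ⇒ 14 ⇒ 9 + 12.** After removal of the two aryl silyl ethers (14), the bond between the ketone carbon and ring B is cut and the ketone carbon is returned to a lactone carbonyl closed on the oxygen of the CH2OH group. This gives cis-fused lactone 9 and aryllithium 12 (from bromide 11, from phenol 10). The neighbouring cut, C-4 to the ketone carbon, would leave the 3,4-cis relation to an intermolecular step. A Friedel–Crafts cut would put a strong Lewis acid on the benzylic ether. A five-membered lactone can bridge C-3 and C-4 only when they are cis, so the epimerizable centre is locked until the last C–C bond is made. The forward step must add the aryl group once and without enolizing the lactone.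

**9 ⇒ 8.** The hydrogens on C-4 and C-5 are removed to give the enol ether C-4=C-5, conjugated with the lactone carbonyl. C-4 becomes trigonal, so 8 has only two stereocentres, and the unit O-1–C-5=C-4–C=O is the product pattern of an acylcyclopropane rearrangement. The forward step is a hydrogenation whose only stable outcome is the cis-fused bicycle.

**8 ⇒ 7 ⇒ 6.** In 8 the bond O-1–C-2 is cut and C-2 is joined to C-4, giving formylcyclopropane lactone 7. The other ring bonds were weighed: O-1–C-5 would be a 5-endo oxa-Michael closure, and C-2–C-3 an aldol that leaves C-3 to be set separately. This cut is driven by about 27 kcal/mol of ring strain, is directed to C-2 by ring A, and sets C-2 by a reversible ionization. In 7 the bonds C-3–C-4 and C-2–C-4 are then cut: a carbene at C-4 and the E alkene C-2=C-3 of a sinapyl ester, diazo ester 6. Compound 6 is achiral and has no ring other than the arene; the product has two new rings, the C-3–C-4 bond and two stereocentres. The forward reaction must choose one alkene face, which is asked of a chiral divalent cobalt porphyrin.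

**6 ⇒ 5 ⇒ 4.** The formyl carbon (the future C-5, with the future O-1) is removed from the diazo carbon to give diazoacetate 5. The diazoacetyl group (the future C-4 and ketone carbon) is removed from oxygen to give allylic alcohol 4, which holds ring A, C-2, C-3 and the CH2OH group. Both forward steps are functional-group chemistry on an achiral compound.

**4 ⇒ 3 ⇒ 2 ⇒ 1.** Ester reduction, Wittig olefination and phenol silylation lead back to syringaldehyde 1.

**11 ⇒ 10.** Silylation of commercial 4-bromo-2,6-dimethoxyphenol 10.

## Roads not taken

Alternative 1: the biomimetic route, and the most obvious one. The cut is C-3–C-4 together with both benzylic C–O bonds. Forward, one-electron oxidation of sinapyl alcohol A1 (FeCl3 or a laccase) gives β–β radical coupling and double quinone methide closure to syringaresinol A2. DDQ oxidation of one of its two homotopic benzylic C–H bonds and hydration then gives 15 directly. This is only two steps, but the free-radical coupling has no control of absolute configuration, so A2 forms as a racemate and must be resolved. The oxidation must also stop after one of two identical positions, in a product that still has an equally activated benzylic C–H bond and two free phenols. The chosen plan sets C-3 by a catalyst and needs no oxidation of the finished skeleton.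

Alternative 2: tandem conjugate addition and aldol on a butenolide. The cuts are C-4 to the ketone carbon and C-2–C-3. Forward, the lithio derivative of dithiane A3 (from aldehyde 2) adds to a butenolide carrying a removable chiral alkoxy group, and the enolate is trapped with aldehyde 2 to give trans lactone A4. Lactone reduction, acid closure of the oxolane through the benzylic cation and dithiane removal would follow. The chemistry is reliable, but the lactone of A4 is the wrong one: its carbonyl must become CH2OH and its alkoxy carbon the ether carbon. That costs a reduction, a selective cyclization and the excision of the auxiliary carbon. The ketone is masked throughout and is unmasked by thiophilic or oxidizing reagents next to electron-rich arenes, and the chirality is stoichiometric. In the chosen plan the lactone carbonyl is already the ketone carbon.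

Alternative 3: Prins–pinacol rearrangement, of which the 3-acyl oxolane is the retron. The cuts are C-2–C-3 and C-4–C-5, with the ketone formed by the pinacol shift. Forward, acetal A5 (a 2,4-diaryl-4-alkenyl-1,3-dioxolane built on aldehyde 2) would ionize with SnCl4, cyclize through a six-membered chair and contract to the aroyl oxolane, all stereocentres coming from one carbinol centre that is consumed. The chair model puts ring A and the C-3 substituent equatorial (2,3-trans, as needed) but delivers the migrating carbon to the face of C-4 that sets the aroyl group trans to the C-3 substituent. The result would be the all-trans C-4 epimer A6. No alkene geometry gives 2,3-trans together with 3,4-cis, and the repair would be an uphill epimerization next to the ketone. A5 is also a tertiary, benzylic, allylic ether on an electron-rich ring that may ionize before it rearranges, and its quaternary carbinol centre needs an asymmetric synthesis of its own. The lactone tether of the chosen plan enforces 3,4-cis by ring size.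

Key step: step 6

**Assumptions and abbreviations.**
- The target is taken as the open keto alcohol of the given SMILES; its ring-chain tautomer (the bicyclic lactol) counts as the same compound.
- Ar = 4-(tert-butyldimethylsilyloxy)-3,5-dimethoxyphenyl; TBS = tert-butyldimethylsilyl.
- [Co(Por*)] is the divalent cobalt complex of the dianion of 5,15-bis[2,6-bis(2,2-dimethylcyclopropane-1-carboxamido)phenyl]-10,20-bis(3,5-di-tert-butylphenyl)porphyrin. Its two antipodes (each with all four amides of one hand) are equally accessible, and the route is written for whichever antipode gives the 3R series.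

## Steps

Step 1
Reactants: 1 syringaldehyde (4-hydroxy-3,5-dimethoxybenzaldehyde)
Product: 2 4-(tert-butyldimethylsilyloxy)-3,5-dimethoxybenzaldehyde (ArCHO)
Conditions: TBSCl, imidazole, DMF, rt
Reagents that add atoms: tert-butyldimethylsilyl chloride, CC(C)(C)[Si](C)(C)Cl
Why: O-silylation of the phenol; the silyl ether, shielded by two ortho methoxy groups, masks the acidic OH through the carbene and organolithium steps and is removed at the end under near-neutral conditions.

Step 2
Reactants: 2 4-(tert-butyldimethylsilyloxy)-3,5-dimethoxybenzaldehyde
Product: 3 ethyl (E)-3-Ar-prop-2-enoate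
Conditions: Ph3P=CHCO2Et, PhMe, 90 °C
Reagents that add atoms: ethyl (triphenylphosphoranylidene)acetate, CCOC(=O)C=P(c1ccccc1)(c1ccccc1)c1ccccc1
Why: Wittig olefination with a stabilized ylide should give the E alkene; the medium is neutral, so the aryl silyl ether is not at risk.

Step 3
Reactants: 3 ethyl (E)-3-Ar-prop-2-enoate
Product: 4 (E)-3-Ar-prop-2-en-1-ol
Conditions: i-Bu2AlH (2.2 equiv), CH2Cl2, −78 °C; aq. potassium sodium tartrate
Reagents that add atoms: none
Why: 1,2-reduction of the conjugated ester by the aluminium hydride should give the allylic alcohol without touching the alkene or the silyl ether.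

Step 4
Reactants: 4 (E)-3-Ar-prop-2-en-1-ol
Product: 5 (E)-3-Ar-prop-2-en-1-yl 2-diazoacetate
Conditions: TsNHN=CHCOCl, PhNMe2, CH2Cl2, 0 °C; then Et3N, 0 °C to rt
Reagents that add atoms: glyoxylic acid chloride p-toluenesulfonylhydrazone, Cc1ccc(cc1)S(=O)(=O)NN=CC(Cl)=O
Why: O-acylation followed by base-induced loss of sulfinate from the tosylhydrazone (Bamford–Stevens-type fragmentation) unveils the diazo ester in one flask; the basic medium protects the ionizable, electron-rich cinnamyl C–O bond.

Step 5
Reactants: 5 (E)-3-Ar-prop-2-en-1-yl 2-diazoacetate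
Product: 6 (E)-3-Ar-prop-2-en-1-yl 2-diazo-3-oxopropanoate
Conditions: [Me2N=CHCl]Cl (from DMF, (COCl)2), 2,6-lutidine, CH2Cl2, 0 °C to rt; then 10% aq. AcOH, rt
Reagents that add atoms: (chloromethylene)dimethyliminium chloride, C[N+](C)=CCl.[Cl-]; water, O
Why: Vilsmeier–Haack-type C-formylation: the nucleophilic diazo carbon attacks the chloroiminium ion, lutidine takes up the HCl, and water hydrolyses the iminium salt to the aldehyde, whose carbon is the future C-5 and whose oxygen is the future O-1.

Step 6
Reactants: 6 (E)-3-Ar-prop-2-en-1-yl 2-diazo-3-oxopropanoate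
Product: 8 (5R,6S)-6-Ar-3,7-dioxabicyclo[3.3.0]oct-1(8)-en-2-one, via formylcyclopropane lactone 7 (not isolated)
Conditions: [Co(Por*)] (2 mol%), PhMe, rt; then Sc(OTf)3 (5 mol%), CH2Cl2, rt
Reagents that add atoms: none
Why: The divalent cobalt porphyrin takes up 6 with loss of N2 to give a cobalt-bound α-formyl-α-ester carbon radical (formally trivalent cobalt); this adds to the alkene carbon remote from ring A (5-exo-trig, closing the γ-lactone and forming the C-3–C-4 bond) and then closes the three-membered ring by 3-exo-tet displacement at the Co–C bond, giving 7 and returning the catalyst, the closest known reaction type being the metalloradical asymmetric intramolecular cyclopropanation of acceptor-substituted allyl diazoacetates by divalent cobalt amidoporphyrins. C-3 is set in the radical addition by the chiral amide pocket of the porphyrin (N–H···O=C hydrogen bonds hold the two carbonyl groups, the tether presents one alkene face) and is not touched again, being neither benzylic nor α to a carbonyl group. Sc(OTf)3 then chelates the lactone and formyl oxygens of 7, and the C-2–C-4 bond, flanked by the aryl donor and two acceptors, breaks heterolytically to a benzylic cation and a scandium enolate, which re-closes through the formyl oxygen to the five-membered ring (O-alkylation with the enolate double bond inside the new ring), the Cloke–Wilson rearrangement of 2-aryl-1-acylcyclopropanes. C-2 is set in this closure under control of C-3, aryl trans to the C-3 substituent, and since the benzylic C–O bond can re-open under the Lewis acid a cis isomer, an E/Z mixture of the alkene or a cis/trans mixture of 7 would all converge on 8. C-4 is trigonal in 8 and is set in step 7. The step needs cyclopropanation to outrun carbene dimerization and C–H insertion (secured by the five-atom tether and the electron-rich styrene), O- rather than C-closure of the zwitterion (secured by release of cyclopropane strain), and closure through the formyl rather than the lactone carbonyl oxygen (secured because the former gives a conjugated β-alkoxy acrylate and the latter a bridgehead ketene acetal).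

Step 7
Reactants: 8 (5R,6S)-6-Ar-3,7-dioxabicyclo[3.3.0]oct-1(8)-en-2-one
Product: 9 (1R,5R,6S)-6-Ar-3,7-dioxabicyclo[3.3.0]octan-2-one
Conditions: H2 (3 atm), Rh/Al2O3, EtOAc, rt
Reagents that add atoms: none
Why: Heterogeneous hydrogenation of the β-alkoxy acrylate C-4=C-5 bond, syn from the face of the C-3 hydrogen, should give the cis-fused lactone and so the 3,4-cis relation of the target; cis fusion is also the thermodynamic outcome (any trans-fused material would drain through the lactone enolate with DBU), and Rh on alumina is preferred to Pd/C to spare the benzylic C-2–O-1 bond.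

Step 8
Reactants: 10 4-bromo-2,6-dimethoxyphenol
Product: 11 (4-bromo-2,6-dimethoxyphenoxy)(tert-butyl)dimethylsilane (ArBr)
Conditions: TBSCl, imidazole, DMF, rt
Reagents that add atoms: tert-butyldimethylsilyl chloride, CC(C)(C)[Si](C)(C)Cl
Why: O-silylation of the phenol gives a bromide that tolerates bromine–lithium exchange and carries the same protecting group as ring A, so one final step frees both phenols.

Step 9
Reactants: 9 (1R,5R,6S)-6-Ar-3,7-dioxabicyclo[3.3.0]octan-2-one; 11 (4-bromo-2,6-dimethoxyphenoxy)(tert-butyl)dimethylsilane
Product: 14 [(3R,4R,5S)-5-Ar-4-(hydroxymethyl)oxolan-3-yl](Ar)methanone, via aryllithium 12 (not isolated), via lithium lactolate 13 (not isolated)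
Conditions: 11, n-BuLi, THF, −78 °C; then 9, THF, −78 °C; aq. NH4Cl, −78 °C to rt
Reagents that add atoms: none
Why: Bromine–lithium exchange gives 12, which should add once to the lactone carbonyl (acyl substitution of a lactone by an aryllithium); the adduct is held as lactolate 13 at −78 °C, so no ketone meets the organolithium and the C-4 proton meets no base before the buffered quench, and ring opening then shows the ketone and the CH2OH group with C-3 and C-4 unchanged.

Step 10
Reactants: 14 [(3R,4R,5S)-5-Ar-4-(hydroxymethyl)oxolan-3-yl](Ar)methanone
Product: 15 ciwujiatone, [(3R,4R,5S)-5-(4-hydroxy-3,5-dimethoxyphenyl)-4-(hydroxymethyl)oxolan-3-yl](4-hydroxy-3,5-dimethoxyphenyl)methanone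
Conditions: Bu4NF, AcOH (1:1), THF, 0 °C
Reagents that add atoms: none
Why: Fluoride cleaves both aryl silyl ethers while acetic acid buffers fluoride and phenoxide, so the β-alkoxy ketone should neither epimerize at C-4 nor open by E1cB; no stereocentre is touched, and any C-2 epimer could be equilibrated toward 2,3-trans through the quinone methide by brief mild acid treatment of the free phenol.

## Compound list

1 | syringaldehyde (4-hydroxy-3,5-dimethoxybenzaldehyde) | O=Cc1cc(OC)c(O)c(OC)c1 | starting material
2 | 4-(tert-butyldimethylsilyloxy)-3,5-dimethoxybenzaldehyde | O=Cc1cc(OC)c(O[Si](C)(C)C(C)(C)C)c(OC)c1 | intermediate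
3 | ethyl (E)-3-[4-(tert-butyldimethylsilyloxy)-3,5-dimethoxyphenyl]prop-2-enoate | CCOC(=O)/C=C/c1cc(OC)c(O[Si](C)(C)C(C)(C)C)c(OC)c1 | intermediate
4 | (E)-3-[4-(tert-butyldimethylsilyloxy)-3,5-dimethoxyphenyl]prop-2-en-1-ol | OC/C=C/c1cc(OC)c(O[Si](C)(C)C(C)(C)C)c(OC)c1 | intermediate
5 | (E)-3-[4-(tert-butyldimethylsilyloxy)-3,5-dimethoxyphenyl]prop-2-en-1-yl 2-diazoacetate | [N-]=[N+]=CC(=O)OC/C=C/c1cc(OC)c(O[Si](C)(C)C(C)(C)C)c(OC)c1 | intermediate
6 | (E)-3-[4-(tert-butyldimethylsilyloxy)-3,5-dimethoxyphenyl]prop-2-en-1-yl 2-diazo-3-oxopropanoate | O=CC(=[N+]=[N-])C(=O)OC/C=C/c1cc(OC)c(O[Si](C)(C)C(C)(C)C)c(OC)c1 | intermediate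
7 | (1S,5R,6S)-6-[4-(tert-butyldimethylsilyloxy)-3,5-dimethoxyphenyl]-2-oxo-3-oxabicyclo[3.1.0]hexane-1-carbaldehyde | O=C1OC[C@@H]2[C@@H](c3cc(OC)c(O[Si](C)(C)C(C)(C)C)c(OC)c3)[C@]12C=O | intermediate (not isolated)
8 | (5R,6S)-6-[4-(tert-butyldimethylsilyloxy)-3,5-dimethoxyphenyl]-3,7-dioxabicyclo[3.3.0]oct-1(8)-en-2-one | O=C1C2=CO[C@H](c3cc(OC)c(O[Si](C)(C)C(C)(C)C)c(OC)c3)[C@H]2CO1 | intermediate
9 | (1R,5R,6S)-6-[4-(tert-butyldimethylsilyloxy)-3,5-dimethoxyphenyl]-3,7-dioxabicyclo[3.3.0]octan-2-one | O=C1[C@H]2CO[C@H](c3cc(OC)c(O[Si](C)(C)C(C)(C)C)c(OC)c3)[C@H]2CO1 | intermediate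
10 | 4-bromo-2,6-dimethoxyphenol | Oc1c(OC)cc(Br)cc1OC | starting material
11 | (4-bromo-2,6-dimethoxyphenoxy)(tert-butyl)dimethylsilane | CC(C)(C)[Si](C)(C)Oc1c(OC)cc(Br)cc1OC | intermediate
12 | [4-(tert-butyldimethylsilyloxy)-3,5-dimethoxyphenyl]lithium | [Li]c1cc(OC)c(O[Si](C)(C)C(C)(C)C)c(OC)c1 | intermediate (not isolated)
13 | lithium (1R,5R,6S)-2,6-bis[4-(tert-butyldimethylsilyloxy)-3,5-dimethoxyphenyl]-3,7-dioxabicyclo[3.3.0]octan-2-olate (configuration at the lactol carbon not defined) | [Li]OC1(c2cc(OC)c(O[Si](C)(C)C(C)(C)C)c(OC)c2)[C@H]2CO[C@H](c3cc(OC)c(O[Si](C)(C)C(C)(C)C)c(OC)c3)[C@H]2CO1 | intermediate (not isolated)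
14 | [(3R,4R,5S)-5-[4-(tert-butyldimethylsilyloxy)-3,5-dimethoxyphenyl]-4-(hydroxymethyl)oxolan-3-yl][4-(tert-butyldimethylsilyloxy)-3,5-dimethoxyphenyl]methanone | COc1cc(C(=O)[C@H]2CO[C@H](c3cc(OC)c(O[Si](C)(C)C(C)(C)C)c(OC)c3)[C@H]2CO)cc(OC)c1O[Si](C)(C)C(C)(C)C | intermediate
15 | ciwujiatone, [(3R,4R,5S)-5-(4-hydroxy-3,5-dimethoxyphenyl)-4-(hydroxymethyl)oxolan-3-yl](4-hydroxy-3,5-dimethoxyphenyl)methanone | COc1cc(C(=O)[C@H]2CO[C@H](c3cc(OC)c(O)c(OC)c3)[C@H]2CO)cc(OC)c1O | target

## Step count and least certain steps

Total: 10 steps. Longest linear sequence: 9 steps (steps 1 to 7, 9 and 10); step 8 is a one-step side branch.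

**Step 6 (key step).** The most likely failure is weak facial discrimination in the radical addition, because a formyl group gives the hydrogen-bonding pocket of the porphyrin less to hold than the ester, cyano or nitro groups of established substrates. Proton loss from the benzylic cation could also compete with ring closure to the strained fused enol ether. Fallback: set out from diazoacetate 5, which also bypasses step 5. Intramolecular cyclopropanation with the chiral dirhodium carboxamidate Rh2(4R-MPPIM)4 (or its 4S antipode) in CH2Cl2, a carbenoid route well established for E-cinnamyl diazoacetates, would give the cyclopropane lactone (1S,5R,6R)-6-Ar-3-oxabicyclo[3.1.0]hexan-2-one F1. Deprotonation at the cyclopropane carbon α to the lactone carbonyl with LiN(i-Pr)2 at −78 °C and C-formylation with 2,2,2-trifluoroethyl formate (retention is forced by the ring fusion) would give 7. The route is rejoined at 7 with the Sc(OTf)3 treatment of step 6.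

**Step 5.** The HCl set free can protonate the diazo carbon or ionize the electron-rich cinnamyl C–O bond before lutidine takes it up, and the chloroiminium ion can attack the arene. Fallback: set out from 5 under base only. DBU-catalysed aldol-type addition of the diazo ester to paraformaldehyde would give (E)-3-Ar-prop-2-en-1-yl 2-diazo-3-hydroxypropanoate F2. Oxidation with Dess–Martin periodinane then gives the aldehyde and rejoins the route at 6.

**Step 7.** Hydrogenolysis of the benzylic C-2–O-1 bond, which in 8 is a vinylogous benzyl ester, may compete with the slow reduction of a push-pull alkene. Fallback: set out from 7, isolated by leaving out the Sc(OTf)3 in step 6. NaBH4 in MeOH/THF at −40 °C should reduce only the aldehyde to give (1S,5R,6S)-6-Ar-1-(hydroxymethyl)-3-oxabicyclo[3.1.0]hexan-2-one F3. Catalytic TfOH in (CF3)2CHOH/CH2Cl2 then opens the aryl-substituted cyclopropane bond with the new hydroxyl oxygen as internal nucleophile (acid-catalysed ring opening of an aryl donor–acceptor cyclopropane by an alcohol). The lactone enol protonates to the cis-fused bicycle, and the route is rejoined at 9 without any alkene to reduce.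

**Step 9.** The aryllithium may enolize the lactone instead of adding, the lactolate may collapse early and take up a second aryl group, and C-4 may epimerize during the quench. Fallback: set out from 9. Me(MeO)NH·HCl with AlMe3 opens the lactone to the Weinreb amide (3R,4R,5S)-5-Ar-4-(hydroxymethyl)-N-methoxy-N-methyloxolane-3-carboxamide F4. Immediate silylation (Et3SiCl, imidazole) prevents re-lactonization and gives the triethylsilyl ether F5. Addition of 12 to this amide stops at the chelated adduct and gives the ketone [(3R,4R,5S)-5-Ar-4-(triethylsilyloxymethyl)oxolan-3-yl](Ar)methanone F6. The conditions of step 10 remove all three silyl groups, and the route is rejoined at 15.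

## Further compounds

F1 | step 6 | (1S,5R,6R)-6-[4-(tert-butyldimethylsilyloxy)-3,5-dimethoxyphenyl]-3-oxabicyclo[3.1.0]hexan-2-one | O=C1OC[C@@H]2[C@@H](c3cc(OC)c(O[Si](C)(C)C(C)(C)C)c(OC)c3)[C@H]12
F2 | step 5 | (E)-3-[4-(tert-butyldimethylsilyloxy)-3,5-dimethoxyphenyl]prop-2-en-1-yl 2-diazo-3-hydroxypropanoate | OCC(=[N+]=[N-])C(=O)OC/C=C/c1cc(OC)c(O[Si](C)(C)C(C)(C)C)c(OC)c1
F3 | step 7 | (1S,5R,6S)-6-[4-(tert-butyldimethylsilyloxy)-3,5-dimethoxyphenyl]-1-(hydroxymethyl)-3-oxabicyclo[3.1.0]hexan-2-one | O=C1OC[C@@H]2[C@@H](c3cc(OC)c(O[Si](C)(C)C(C)(C)C)c(OC)c3)[C@]12CO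
F4 | step 9 | (3R,4R,5S)-5-[4-(tert-butyldimethylsilyloxy)-3,5-dimethoxyphenyl]-4-(hydroxymethyl)-N-methoxy-N-methyloxolane-3-carboxamide | CON(C)C(=O)[C@H]1CO[C@H](c2cc(OC)c(O[Si](C)(C)C(C)(C)C)c(OC)c2)[C@H]1CO
F5 | step 9 | (3R,4R,5S)-5-[4-(tert-butyldimethylsilyloxy)-3,5-dimethoxyphenyl]-N-methoxy-N-methyl-4-(triethylsilyloxymethyl)oxolane-3-carboxamide | CON(C)C(=O)[C@H]1CO[C@H](c2cc(OC)c(O[Si](C)(C)C(C)(C)C)c(OC)c2)[C@H]1CO[Si](CC)(CC)CC
F6 | step 9 | [(3R,4R,5S)-5-[4-(tert-butyldimethylsilyloxy)-3,5-dimethoxyphenyl]-4-(triethylsilyloxymethyl)oxolan-3-yl][4-(tert-butyldimethylsilyloxy)-3,5-dimethoxyphenyl]methanone | COc1cc(C(=O)[C@H]2CO[C@H](c3cc(OC)c(O[Si](C)(C)C(C)(C)C)c(OC)c3)[C@H]2CO[Si](CC)(CC)CC)cc(OC)c1O[Si](C)(C)C(C)(C)C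
A1 | alternative 1 | sinapyl alcohol, (E)-4-(3-hydroxyprop-1-en-1-yl)-2,6-dimethoxyphenol | OC/C=C/c1cc(OC)c(O)c(OC)c1
A2 | alternative 1 | syringaresinol, 4,4'-[(1S,3aR,4S,6aR)-tetrahydro-1H,3H-furo[3,4-c]furan-1,4-diyl]bis(2,6-dimethoxyphenol) (the enantiomer that maps onto the target) | COc1cc([C@@H]2[C@H]3CO[C@H](c4cc(OC)c(O)c(OC)c4)[C@H]3CO2)cc(OC)c1O
A3 | alternative 2 | 2-[4-(tert-butyldimethylsilyloxy)-3,5-dimethoxyphenyl]-1,3-dithiane | COc1cc(C2SCCCS2)cc(OC)c1O[Si](C)(C)C(C)(C)C
A4 | alternative 2 | (3S,4R)-3-{[4-(tert-butyldimethylsilyloxy)-3,5-dimethoxyphenyl](hydroxy)methyl}-4-{2-[4-(tert-butyldimethylsilyloxy)-3,5-dimethoxyphenyl]-1,3-dithian-2-yl}oxolan-2-one (carbinol centre not defined; drawn without the auxiliary) | O=C1OC[C@H](C2(c3cc(OC)c(O[Si](C)(C)C(C)(C)C)c(OC)c3)SCCCS2)[C@H]1C(O)c1cc(OC)c(O[Si](C)(C)C(C)(C)C)c(OC)c1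
A5 | alternative 3 | (4R)-2,4-bis[4-(tert-butyldimethylsilyloxy)-3,5-dimethoxyphenyl]-4-[(E)-3-(tert-butyldimethylsilyloxy)prop-1-en-1-yl]-1,3-dioxolane (acetal carbon not defined) | COc1cc(C2OC[C@](c3cc(OC)c(O[Si](C)(C)C(C)(C)C)c(OC)c3)(/C=C/CO[Si](C)(C)C(C)(C)C)O2)cc(OC)c1O[Si](C)(C)C(C)(C)C
A6 | alternative 3 | [(3S,4R,5S)-5-[4-(tert-butyldimethylsilyloxy)-3,5-dimethoxyphenyl]-4-(tert-butyldimethylsilyloxymethyl)oxolan-3-yl][4-(tert-butyldimethylsilyloxy)-3,5-dimethoxyphenyl]methanone (all-trans, the C-4 epimer) | COc1cc(C(=O)[C@@H]2CO[C@H](c3cc(OC)c(O[Si](C)(C)C(C)(C)C)c(OC)c3)[C@H]2CO[Si](C)(C)C(C)(C)C)cc(OC)c1O[Si](C)(C)C(C)(C)C
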